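**Retrosynthetic overview**
1. Enabling feature: C5 carries the ring oxygen O1 (acylated by the lactone carbonyl C2) and a CH2OH group, so O1–C2(=O) together with C5–CH2–O is a 1,3-dioxolan-2-one (ethylene carbonate) ring in disguise. C3 lies between the C4 carbonyl and the side-chain ketone, so it is the acidic carbon of a 1,3-diketone.
2. Key disconnection: target 13 is the ring-contracted isomer of the 4-(β-ketoacyl)-1,3-dioxolan-2-one 12 (C2–C3, Claisen-type attack of C3 on the carbonate carbon, CH2OH released). 12 arises from β-keto thioester 10 and racemic 4-chloro-1,3-dioxolan-2-one 11 by an enantioconvergent nickel-catalysed reductive acyl coupling (C4–C5, sets C5). Both bonds are made in one flask operation.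
3. 10 comes from acyl Meldrum's acid 7 (acylketene capture by pyridine-2-thiol); 7 from acid 5 and Meldrum's acid.
4. 5 comes from copper-catalysed coupling of the Grignard reagent of (S)-1-bromo-2-methylbutane with 12-bromododecanoic acid; the side-chain stereocentre is taken from the chiral pool.
5. Ring order: the dioxolanone ring is bought and used as a temporary ring; the furanone ring is the only ring formed (step 4), as the dioxolanone opens.

Key step: step 4

Assumption: the sense of induction of the chiral nickel catalyst in step 4 cannot be predicted with certainty; both antipodes of the ligand are equally available, and the first run shows which one delivers the (5S) series. Compound 11 is used as the commercial racemate.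

**Step 1**
Reactants: 1 (S)-1-bromo-2-methylbutane; 2 12-bromododecanoic acid
Product: 5 (S)-14-methylhexadecanoic acid, via (S)-2-methylbutylmagnesium bromide 3 (not isolated), via chloromagnesium 12-bromododecanoate 4 (not isolated)
Conditions: Mg turnings, THF, 45 °C (gives 3); 2, MeMgCl (1.0 equiv), THF, −20 °C (gives 4); 3 (1.5 equiv) added to 4, Li2CuCl4 (3 mol%), −20 → 20 °C; 1 M HCl
Reagents that add atoms: none
Why: Copper-catalysed cross-coupling of a primary alkyl Grignard reagent with a primary alkyl bromide, with the acid masked as its magnesium salt; the stereocentre of 1 is not at the reacting carbon and is carried through unchanged.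

**Step 2**
Reactants: 5 (S)-14-methylhexadecanoic acid; 6 Meldrum's acid (2,2-dimethyl-1,3-dioxane-4,6-dione)
Product: 7 5-[(14S)-1-hydroxy-14-methylhexadecylidene]-2,2-dimethyl-1,3-dioxane-4,6-dione (acyl Meldrum's acid, enol form)
Conditions: DCC (1.1 equiv), DMAP (1.2 equiv), CH2Cl2, 0 → 20 °C
Reagents that add atoms: none
Why: Carbodiimide/DMAP (Steglich-type) C-acylation of Meldrum's acid, a standard route to acyl Meldrum's acids; no stereocentre is touched.

**Step 3**
Reactants: 7 acyl Meldrum's acid; 8 pyridine-2-thiol
Product: 10 S-(pyridin-2-yl) (16S)-16-methyl-3-oxooctadecanethioate, via acylketene 9 (not isolated)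
Conditions: toluene, 85 °C
Reagents that add atoms: none
Why: Thermal retro-[4+2] fragmentation of the acyl Meldrum's acid (loss of acetone and CO2) gives acylketene 9, which is captured by the thiol; this is the usual preparation of β-keto thioesters.

**Step 4**
Reactants: 10 S-(pyridin-2-yl) (16S)-16-methyl-3-oxooctadecanethioate; 11 rac-4-chloro-1,3-dioxolan-2-one
Product: 13 (5S)-4-hydroxy-5-(hydroxymethyl)-3-[(14S)-14-methylhexadecanoyl]furan-2(5H)-one, via dioxolanone diketone 12 (not isolated)
Conditions: NiBr2·diglyme (10 mol%), chiral Ph-BOX [2,2'-(propane-2,2-diyl)bis(4-phenyl-4,5-dihydrooxazole)] (12 mol%, the enantiomer that gives 13), Mn powder (3 equiv), 11 (2 equiv), DMA/THF, 0 → 20 °C; then DBU (2 equiv), 20 °C; 1 M HCl work-up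
Reagents that add atoms: none
Why: Proposed new method: zerovalent nickel inserts into the acyl C–S bond of 10, chlorine-atom abstraction from either enantiomer of 11 gives the planar 2-oxo-1,3-dioxolan-4-yl radical, and its capture by the chiral acylnickel complex followed by reductive elimination forms C4–C5 (manganese turns the catalyst over); this merges two known reaction types, the nickel/bis(oxazoline)-catalysed asymmetric reductive coupling of acyl electrophiles with racemic secondary alkyl chlorides and the enantioconvergent nickel coupling of racemic 1-haloalkyl esters through 1-acyloxyalkyl radicals. Because 12 is a 1,3-diketone, the pyridine-2-thiolate set free (then DBU) deprotonates C3, which attacks the carbonate carbon C2, the Claisen-type closure known for acyloin carbonates and for Lacey–Dieckmann cyclisations. The furanone ring closes in the 5-exo-trig mode and collapse of the tetrahedral intermediate expels the primary alkoxide, so the dioxolanone ring opens and the CH2OH group appears without any protecting group (12 and 13 are isomers). The only new stereocentre, C5, is set by the chiral ligand in the radical-capture and reductive-elimination event, on which both enantiomers of 11 converge; it should not erode afterwards because C3, not C5, is the acidic site of 12 and the product is held as the tetronate. The step needs C- over O-acylation and the five- over the six-membered lactone: O-attack of the diketonate and expulsion of O1 instead of the CH2–O oxygen are reversible under the basic conditions, and the doubly stabilised 3-acyltetronate anion is the thermodynamic sink. Chemoselectivity in the coupling rests on the weak, oxygen-activated C–Cl bond of 11 (radical partner) and the fast oxidative addition of the 2-pyridyl thioester (acyl partner).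

**Compound list**
1 | (S)-1-bromo-2-methylbutane | CC[C@H](C)CBr | starting material
2 | 12-bromododecanoic acid | OC(=O)CCCCCCCCCCCBr | starting material
3 | (S)-2-methylbutylmagnesium bromide | CC[C@H](C)C[Mg]Br | intermediate (not isolated)
4 | chloromagnesium 12-bromododecanoate | [O-]C(=O)CCCCCCCCCCCBr.[Mg+2].[Cl-] | intermediate (not isolated)
5 | (S)-14-methylhexadecanoic acid | CC[C@H](C)CCCCCCCCCCCCC(=O)O | intermediate
6 | Meldrum's acid (2,2-dimethyl-1,3-dioxane-4,6-dione) | CC1(C)OC(=O)CC(=O)O1 | starting material
7 | 5-[(14S)-1-hydroxy-14-methylhexadecylidene]-2,2-dimethyl-1,3-dioxane-4,6-dione | CC[C@H](C)CCCCCCCCCCCCC(O)=C1C(=O)OC(C)(C)OC1=O | intermediate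
8 | pyridine-2-thiol | Sc1ccccn1 | starting material
9 | (16S)-16-methyloctadec-1-ene-1,3-dione (acylketene) | CC[C@H](C)CCCCCCCCCCCCC(=O)C=C=O | intermediate (not isolated)
10 | S-(pyridin-2-yl) (16S)-16-methyl-3-oxooctadecanethioate | CC[C@H](C)CCCCCCCCCCCCC(=O)CC(=O)Sc1ccccn1 | intermediate
11 | rac-4-chloro-1,3-dioxolan-2-one (chloroethylene carbonate) | ClC1COC(=O)O1 | starting material
12 | (4S)-4-[(16S)-16-methyl-3-oxooctadecanoyl]-1,3-dioxolan-2-one | CC[C@H](C)CCCCCCCCCCCCC(=O)CC(=O)[C@@H]1COC(=O)O1 | intermediate (not isolated)
13 | (5S)-4-hydroxy-5-(hydroxymethyl)-3-[(14S)-14-methylhexadecanoyl]furan-2(5H)-one | CC[C@H](C)CCCCCCCCCCCCC(=O)C1=C(O)[C@H](CO)OC1=O | target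

**Total step count:** 4. **Longest linear sequence:** 4 (steps 1 to 4).

**Steps most likely to fail**

1. Step 4 (Proposed new method). What may go wrong: poor enantiofacial discrimination when the small planar dioxolanyl radical is captured at nickel, together with loss of 11 by dehydrochlorination. Fallback with known chemistry, setting out from 7 and coming back at 13: purchased methyl (S)-2,3-dihydroxypropanoate is tritylated at the primary hydroxyl (TrCl, Et3N, DMAP, CH2Cl2) to give methyl (S)-2-hydroxy-3-(trityloxy)propanoate F1. Heating 7 with F1 (toluene, 100 °C) traps acylketene 9 at the secondary hydroxyl and should give methyl (S)-2-[(16S)-16-methyl-3-oxooctadecanoyloxy]-3-(trityloxy)propanoate F2. Lacey–Dieckmann cyclisation (TBAF, THF, 20 °C) should give (5S)-4-hydroxy-3-[(14S)-14-methylhexadecanoyl]-5-(trityloxymethyl)furan-2(5H)-one F3, and detritylation (TFA, CH2Cl2, 0 °C) gives 13. In this fallback C5 comes from the chiral pool.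

2. Step 3. What may go wrong: thermal re-elimination of pyridine-2-thiol from the activated thioester, so that acylketene 9 dimerises or is lost. Fallback setting out from 5 and coming back at 10: 5 is converted (1H-benzotriazole, SOCl2, CH2Cl2) into 1-[(14S)-14-methylhexadecanoyl]-1H-benzotriazole F4. F4 then C-acylates purchased S-(pyridin-2-yl) ethanethioate under magnesium-mediated soft enolisation (MgBr2·OEt2, i-Pr2NEt, CH2Cl2, 20 °C) to give 10 without any heating.

3. Step 1. What may go wrong: homocoupling and β-hydride loss of Grignard reagent 3 outrunning the cross-coupling with the sparingly soluble magnesium carboxylate 4. Fallback setting out from 1 and coming back at 5: 1 and PPh3 (neat, 120 °C) give (S)-(2-methylbutyl)triphenylphosphonium bromide F5. Wittig reaction (NaN(SiMe3)2, THF, −78 °C) with purchased methyl 12-oxododecanoate should give methyl (12Z,14S)-14-methylhexadec-12-enoate F6. Diimide reduction (2-nitrobenzenesulfonyl hydrazide, Et3N, CH2Cl2), chosen to avoid alkene migration into the allylic stereocentre, gives methyl (S)-14-methylhexadecanoate F7, and saponification (LiOH, THF/H2O) gives 5.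

**Further compounds**
F1 | step 4 | methyl (S)-2-hydroxy-3-(trityloxy)propanoate | COC(=O)[C@@H](O)COC(c1ccccc1)(c1ccccc1)c1ccccc1
F2 | step 4 | methyl (S)-2-[(16S)-16-methyl-3-oxooctadecanoyloxy]-3-(trityloxy)propanoate | CC[C@H](C)CCCCCCCCCCCCC(=O)CC(=O)O[C@@H](COC(c1ccccc1)(c1ccccc1)c1ccccc1)C(=O)OC
F3 | step 4 | (5S)-4-hydroxy-3-[(14S)-14-methylhexadecanoyl]-5-(trityloxymethyl)furan-2(5H)-one | CC[C@H](C)CCCCCCCCCCCCC(=O)C1=C(O)[C@H](COC(c2ccccc2)(c2ccccc2)c2ccccc2)OC1=O
F4 | step 3 | 1-[(14S)-14-methylhexadecanoyl]-1H-benzotriazole | CC[C@H](C)CCCCCCCCCCCCC(=O)n1nnc2ccccc21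
F5 | step 1 | (S)-(2-methylbutyl)triphenylphosphonium bromide | CC[C@H](C)C[P+](c1ccccc1)(c1ccccc1)c1ccccc1.[Br-]
F6 | step 1 | methyl (12Z,14S)-14-methylhexadec-12-enoate | CC[C@H](C)/C=C\CCCCCCCCCCC(=O)OC
F7 | step 1 | methyl (S)-14-methylhexadecanoate | CC[C@H](C)CCCCCCCCCCCCC(=O)OC
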